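## The problem

1. Target **18** is a spiroaxane sesquiterpene fused through a cis-dihydropyran to a 3,5-diformylphloroglucinol. Ring A is the arene C1′–C6′, ring B the pyran (O, C5, C4, C7′, C1′, C2′), ring C the cyclopentane C1–C5 and ring D the cyclohexene C1, C6–C10. C1 is the spiro carbon, C4 carries CH3 and the benzylic C7′ (isobutyl), C5 the ether oxygen, C7 the isopropyl group and C10 a methyl group.
2. Five stereocentres (1R,4S,5R,10R,7′R) must be set: the spiro quaternary C1 next to C10, the quaternary C4, the ether carbon C5 locked between the two, and the benzylic C7′.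
3. Ring B is attached the wrong way round for a polar cycloaddition: the oxygen sits on the secondary C5 and the benzylic carbon on the fully substituted C4. Both also sit on the face of ring C that is syn to C10, whose methyl group (cis to C5 on ring D) leans over that face.
4. Consequently H5, the C4 methyl group and H7′ all lie on one face of ring B, the open one syn to the vinylic C6–H. These three groups, not the arene, are the ones that substrate control can deliver: C1 can control C5, C5 can control C4 through the cis ring fusion, and the finished B/C bicycle can control C7′.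
5. The feature that makes the key step possible is the array C5(–O)–C1(spiro)–C6=C7 together with the bridge C2–C3–C4. An oxygenated carbon bonded to an allylic all-carbon quaternary centre is the retron of a palladium-mediated oxidative ring expansion of a 1-(cyclohex-1-enyl)cyclobutanol, in which C5, C4, C3 and C2 are the four carbons of cyclobutanone.
6. Sensitive elements are the trisubstituted C6=C7 bond (protic acid, electrophiles), the acidic and oxidisable diformylphloroglucinol (bases, hydrides, organometallics) and C7′–H, which is prone to ortho-quinone methide formation. The formyl groups are therefore best introduced last.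

## Retrosynthesis

**18 ⇒ 16.** The two aryl–CHO bonds at C3′ and C5′ are cut first. Free formyl groups would not survive the borohydride, the organometallic reagent or the silane/acid steps that build ring B, whereas C3′ and C5′ are the only unsubstituted positions of a phloroglucinol ring and are strongly activated. The forward step must formylate twice without touching C6=C7.

**16 ⇒ 15 ⇒ 14.** At C7′ the C–H bond and the C–CH2 bond of the isobutyl group are cut, leading through carbinol **15** to chromanone **14**. A cation at C7′ is stabilised by three ring-A oxygens, and hydrogen is the group that lies on the open face, so it should arrive last and the carbon first. The opposite order is stereocomplementary and is kept in reserve. The forward steps are addition of an isobutyl nucleophile to a hindered, non-enolisable ketone, face-selective hydride capture, and removal of the phenol protecting groups.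

**14 ⇒ 12.** The C4–CH3 and C5–H bonds are cut together, which flattens ring B to chromone **12**. Both groups lie on the same face, syn to C6–H, so a conjugate reduction followed by enolate methylation can set C5 and then C4. The neighbouring cut, C4–C7′ at this stage (an enolate at C4 plus a benzylic electrophile), would bring the large group in from the open face and give the C4 epimer. Two stereocentres disappear; the forward reaction needs 1,4-hydride delivery to a hindered β-carbon and C-methylation of the resulting enolate.

**12 ⇒ 11 ⇒ 7 + 8.** The two aryl ether bonds at C4′ and C6′ are cut (SNAr on difluorochromone **11**), then ring B itself at C4–C7′ and O–C2′. This leads to spiro ketone **7** and commercial 2,4,6-trifluorobenzoyl chloride **8**. The carbonyl group of **7** dictates the regiochemistry that a cycloaddition cannot give: C4 is its only enolisable position and its oxygen becomes the ring oxygen on C5. The forward reactions are a C-acylation and an intramolecular SNAr, both standard.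

**7 ⇒ 6 (key step).** The C1–C2 bond is cut and C2 reconnected to C5, and the C6=C7 bond is traded for C1=C6. This gives alkenylcyclobutanol **6**. The spiro centre, the C5 carbonyl group and the position of the ring-D double bond all arise in one strain-releasing 1,2-shift. Spiro-annulation of a menthone-type ketone was rejected because the second bond at C1 enters anti to the C10 methyl group, which puts C5 on the wrong side unless two ketones are differentiated later. The forward reaction must transfer the configuration of C10 to C1 and place the double bond at C6=C7 only.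

**6 ⇒ 3 + 4 ⇒ 2 ⇒ 1.** The bond between C1 and the carbinol carbon is cut: alkenyllithium **5** from trisylhydrazone **3** (Shapiro reaction) adds to cyclobutanone **4**. Hydrazone **3** comes from trans-carvomenthone **2**, and **2** from (+)-dihydrocarvone **1** by saturation of the isopropenyl group. The chiral pool supplies C10 with the correct configuration and a trans C7 centre that directs the key step and is then erased.

## Roads not taken

Alternative 1: (the most obvious) Cut O–C5 and C4–C7′ at once, i.e. a hetero-Diels–Alder reaction of ortho-quinone methide A2 (from 2,4-diformylphloroglucinol and 3-methylbutanal) with the sesquiterpene diene A1. In this polar, asynchronous cycloaddition the methide carbon bonds to the less substituted alkene carbon and the oxygen to the more substituted one. A1 should therefore give the constitutional isomer A3, with oxygen on C4 and C7′ on C5. The heterodiene would also approach C4=C5 anti to the C10 methyl group, the face opposite to the one that carries ring B in **18**. A1 is no easier to make than **7**. The chosen plan makes the regiochemistry a consequence of the C5 carbonyl group and brings only H and CH3 in from the open face.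

Alternative 2: Keep the cycloaddition but reverse its polarity with a temporary oxygen. Silyl enol ether A4 (from the 4-methyl derivative of **7**) and A2 should give ketal A5, with C7′ on C4 and two oxygens on C5; Et3SiH/BF3·OEt2 would then remove the extra oxygen. This is three steps shorter and fixes the regiochemistry. However, the C4–C7′ bond still has to form on the face covered by the C10 methyl group, so the likely product is the C4 epimer, which cannot be corrected at a quaternary centre. The ketal reduction would also have to spare two free formyl groups. The chosen plan attaches C7′ before the methyl group for exactly this reason.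

Alternative 3: Strain-release methylation. Condensation of **7**, 2,4-diformylphloroglucinol and 3-methylbutanal (enamine plus A2) would give 4H-chromene A6. Cyclopropanation of its enol ether bond C4=C5 (Et2Zn/CH2I2) would give A7, and acid/Et3SiH opening of the cyclopropyl ether would deliver CH3 to C4 and H to C5 from the open face, three steps from **7**. It was set aside for three reasons. C7′ is created in the condensation, far from C1 and without a controlling element. The EtZnCH2I carbenoid must choose a hindered aryl enol ether over C6=C7 in the presence of free phenols and aldehydes. The final ionic reduction again meets the formyl groups. In the chosen route C7′ is set last, next to the finished ring fusion, and the arene stays protected and formyl-free until the end.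

Key step: step 4

Assumption: commercial (+)-dihydrocarvone is taken as its major (2R,5R)-trans isomer; the minor C2 epimer it contains is removed when hydrazone **3** is recrystallised.

## Route

Step 1
Reactants: 1 (2R,5R)-2-methyl-5-(prop-1-en-2-yl)cyclohexan-1-one [(+)-dihydrocarvone]
Product: 2 (2R,5R)-2-methyl-5-(propan-2-yl)cyclohexan-1-one (trans-carvomenthone)
Conditions: H2 (1 atm), RhCl(PPh3)3 (2 mol %), benzene–EtOH, rt
Reagents that add atoms: none
Why: Homogeneous hydrogenation with RhCl(PPh3)3 should saturate only the 1,1-disubstituted isopropenyl bond; the neutral conditions leave the ketone and the epimerisable C2 (future C10) untouched.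

Step 2
Reactants: 2 (2R,5R)-2-methyl-5-(propan-2-yl)cyclohexan-1-one
Product: 3 N′-[(1E,2R,5R)-2-methyl-5-(propan-2-yl)cyclohexylidene]-2,4,6-tri(propan-2-yl)benzenesulfonohydrazide
Conditions: 2,4,6-(i-Pr)3C6H2SO2NHNH2, HCl (cat.), MeCN, rt; recrystallisation
Reagents that add atoms: 2,4,6-tri(propan-2-yl)benzenesulfonohydrazide CC(C)c1cc(C(C)C)c(S(=O)(=O)NN)c(C(C)C)c1
Why: Acid-catalysed condensation to the sulfonylhydrazone; the N–N bond should take the E geometry, anti to the branched C2, and recrystallisation frees the trans hydrazone from the minor C2 epimer.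

Step 3
Reactants: 3 N′-[(1E,2R,5R)-2-methyl-5-(propan-2-yl)cyclohexylidene]-2,4,6-tri(propan-2-yl)benzenesulfonohydrazide; 4 cyclobutanone
Product: 6 1-[(3S,6R)-6-methyl-3-(propan-2-yl)cyclohex-1-en-1-yl]cyclobutan-1-ol, via alkenyllithium 5 (not isolated)
Conditions: n-BuLi (2.2 equiv), TMEDA–hexane, −78 → 0 °C; then 4, THF, −78 °C
Reagents that add atoms: none
Why: Shapiro reaction: n-BuLi forms the dianion by removing a hydrogen from the unbranched α-CH2 syn to the sulfonamide nitrogen, and loss of sulfinate and N2 gives alkenyllithium 5 with the double bond away from the methyl-bearing carbon, so neither stereocentre is touched. 5 should add to the strained carbonyl group of cyclobutanone faster than it enolises it.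

Step 4
Reactants: 6 1-[(3S,6R)-6-methyl-3-(propan-2-yl)cyclohex-1-en-1-yl]cyclobutan-1-ol
Product: 7 (5R,10R)-10-methyl-7-(propan-2-yl)spiro[4.5]dec-6-en-1-one
Conditions: Pd(OAc)2 (10 mol %), 1,4-benzoquinone (1.2 equiv), THF, 45 °C
Reagents that add atoms: none
Why: Divalent palladium binds the C1=C6 bond of 6 and a cyclobutane C–C bond migrates from the carbinol carbon (future C5) to C1 anti to the metal, enlarging the strained four-membered ring (about 26 kcal/mol) to the cyclopentanone; the alkylpalladium species at C6 then loses H7 by syn β-hydride elimination and benzoquinone returns zerovalent palladium to the divalent state. The closest known reaction type is the Wacker-type oxidative semipinacol ring expansion of 1-alkenylcyclobutanols to α-quaternary cyclopentanones, which includes 1-(cycloalk-1-enyl)cyclobutanols giving β,γ-unsaturated spiro ketones. Ring C is closed by a 1,2-alkyl shift (C2 moves from C5 to C1), not by a cyclisation, so no Baldwin constraint applies. The new stereocentre C1 is set by the two allylic substituents, which are trans in 6: the migrating C2 enters anti to the C10 methyl group on the neighbouring carbon and palladium sits on the opposite face, anti to the C7 isopropyl group, so both steric demands are met in one anti addition and C5 ends up cis to the C10 methyl group as in 18. The C7 stereocentre inherited from dihydrocarvone serves only as this control element and as the source of the syn hydrogen, and is erased when C6=C7 forms. The elimination has no regiochemical choice because C1 is quaternary, and for the same reason the double bond cannot move into conjugation. The step needs migration to beat β-carbon elimination of a palladium alkoxide (ring opening) and needs the palladium hydride removed before it re-adds; the first is favoured by alkene coordination, the second by benzoquinone.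

Step 5
Reactants: 7 (5R,10R)-10-methyl-7-(propan-2-yl)spiro[4.5]dec-6-en-1-one; 8 2,4,6-trifluorobenzoyl chloride
Product: 11 (1R,6R)-6′,8′-difluoro-6-methyl-3-(propan-2-yl)-1′,2′-dihydro-9′H-spiro[cyclohex-2-ene-1,3′-cyclopenta[b]chromen]-9′-one, via lithium enolate 9 (not isolated), via 1,3-diketone 10 (not isolated)
Conditions: LiN(SiMe3)2 (2.2 equiv), THF, −78 °C; 8, −78 → 0 °C; then K2CO3, DMF, 80 °C
Reagents that add atoms: none
Why: Claisen-type C-acylation of the lithium enolate, which can only form towards C4 because C1 is quaternary, followed by intramolecular SNAr in which the enol oxygen on C5 displaces an ortho fluoride activated by the aryl ketone (the 2-fluorobenzoyl route to chromones). This makes the C4–C7′ and O–C2′ bonds of ring B with the regiochemistry fixed by the carbonyl group of 7.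

Step 6
Reactants: 11 (1R,6R)-6′,8′-difluoro-6-methyl-3-(propan-2-yl)-1′,2′-dihydro-9′H-spiro[cyclohex-2-ene-1,3′-cyclopenta[b]chromen]-9′-one
Product: 12 (1R,6R)-6′,8′-bis[(4-methoxyphenyl)methoxy]-6-methyl-3-(propan-2-yl)-1′,2′-dihydro-9′H-spiro[cyclohex-2-ene-1,3′-cyclopenta[b]chromen]-9′-one
Conditions: 4-MeOC6H4CH2OH (2.5 equiv), NaH, DMF, 0 → 60 °C
Reagents that add atoms: (4-methoxyphenyl)methanol COc1ccc(CO)cc1
Why: Twofold SNAr: the fluorides ortho and para to the chromone carbonyl group are displaced by the alkoxide, while C5, the other electrophilic site, is shielded by the adjacent quaternary C1.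

Step 7
Reactants: 12 (1R,6R)-6′,8′-bis[(4-methoxyphenyl)methoxy]-6-methyl-3-(propan-2-yl)-1′,2′-dihydro-9′H-spiro[cyclohex-2-ene-1,3′-cyclopenta[b]chromen]-9′-one
Product: 14 (1R,3a′S,6R,9a′R)-6′,8′-bis[(4-methoxyphenyl)methoxy]-6,9a′-dimethyl-3-(propan-2-yl)-1′,2′,3a′,9a′-tetrahydro-9′H-spiro[cyclohex-2-ene-1,3′-cyclopenta[b]chromen]-9′-one, via lithium enolate 13 (not isolated)
Conditions: LiBH(s-Bu)3 (1.2 equiv), THF, −78 °C; then MeI, DMPU, −78 → −20 °C
Reagents that add atoms: iodomethane CI
Why: Conjugate reduction of the chromone and trapping of the enolate with MeI (reductive alkylation). Hydride should enter at C5 on the face syn to the vinylic C6–H, because the C10 methyl group covers the other face, and this sets C5; MeI then attacks the enolate carbon C4 on the side of H5, the only approach that leaves rings B and C cis-fused, and sets the quaternary C4.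

Step 8
Reactants: 14 (1R,3a′S,6R,9a′R)-6′,8′-bis[(4-methoxyphenyl)methoxy]-6,9a′-dimethyl-3-(propan-2-yl)-1′,2′,3a′,9a′-tetrahydro-9′H-spiro[cyclohex-2-ene-1,3′-cyclopenta[b]chromen]-9′-one
Product: 15 (1R,3a′S,6R,9a′R)-6′,8′-bis[(4-methoxyphenyl)methoxy]-6,9a′-dimethyl-9′-(2-methylpropyl)-3-(propan-2-yl)-1′,2′,9′,9a′-tetrahydro-3a′H-spiro[cyclohex-2-ene-1,3′-cyclopenta[b]chromen]-9′-ol (either C9′ epimer)
Conditions: i-BuLi, CeCl3, THF, −78 °C
Reagents that add atoms: (2-methylpropyl)lithium [Li]CC(C)C
Why: 1,2-Addition of the weakly basic organocerium reagent i-BuCeCl2 (Imamoto conditions) to the hindered, non-enolisable aryl ketone; the configuration of the carbinol carbon does not matter because it is ionised in step 9.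

Step 9
Reactants: 15 (1R,3a′S,6R,9a′R)-6′,8′-bis[(4-methoxyphenyl)methoxy]-6,9a′-dimethyl-9′-(2-methylpropyl)-3-(propan-2-yl)-1′,2′,9′,9a′-tetrahydro-3a′H-spiro[cyclohex-2-ene-1,3′-cyclopenta[b]chromen]-9′-ol
Product: 16 (1R,3a′R,6R,9′R,9a′S)-6,9a′-dimethyl-9′-(2-methylpropyl)-3-(propan-2-yl)-1′,2′,9′,9a′-tetrahydro-3a′H-spiro[cyclohex-2-ene-1,3′-cyclopenta[b]chromene]-6′,8′-diol
Conditions: Et3SiH (6 equiv), CF3CO2H (10 vol %), CH2Cl2, −20 → 0 °C
Reagents that add atoms: none
Why: Ionic hydrogenation (Kursanov–Parnes type): the carbinol ionises to a C7′ cation stabilised by three ring-A oxygens and Et3SiH should deliver hydride to the face syn to the C4 methyl group, anti to the pseudo-axial C3 of the cis-fused ring C, to give 7′R. The same acid cleaves both 4-methoxybenzyl ethers, whose cations the silane reduces to 4-methylanisole. Ionisation at C7′ and at the benzylic ethers should be much faster than protonation of the hindered C6=C7 bond at this acid strength and temperature.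

Step 10
Reactants: 16 (1R,3a′R,6R,9′R,9a′S)-6,9a′-dimethyl-9′-(2-methylpropyl)-3-(propan-2-yl)-1′,2′,9′,9a′-tetrahydro-3a′H-spiro[cyclohex-2-ene-1,3′-cyclopenta[b]chromene]-6′,8′-diol
Product: 18 (1R,3a′R,6R,9′R,9a′S)-6′,8′-dihydroxy-6,9a′-dimethyl-9′-(2-methylpropyl)-3-(propan-2-yl)-1′,2′,9′,9a′-tetrahydro-3a′H-spiro[cyclohex-2-ene-1,3′-cyclopenta[b]chromene]-5′,7′-dicarbaldehyde (CNP0121396.1), via bis-iminium salt 17 (not isolated)
Conditions: POCl3, DMF, EtOAc, 0 °C → rt; then H2O, 50 °C
Reagents that add atoms: N,N-dimethylformamide CN(C)C=O; water O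
Why: Twofold Vilsmeier–Haack formylation at C3′ and C5′, the only free positions of the phloroglucinol ring and each ortho or para to three oxygen substituents, followed by hydrolysis of the bis-iminium salt. The same reagent converts phloroglucinol itself into its 2,4-diformyl derivative, and it does not attack an isolated trisubstituted alkene.

## Compound list

In the systematic names C1 is the spiro carbon, C6 is C10 of the text, C3a′ is C5, C9a′ is C4 and C9′ is C7′.

1 | (2R,5R)-2-methyl-5-(prop-1-en-2-yl)cyclohexan-1-one, (+)-dihydrocarvone | O=C1C[C@H](C(C)=C)CC[C@H]1C | starting material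
2 | (2R,5R)-2-methyl-5-(propan-2-yl)cyclohexan-1-one | O=C1C[C@H](C(C)C)CC[C@H]1C | intermediate
3 | N′-[(1E,2R,5R)-2-methyl-5-(propan-2-yl)cyclohexylidene]-2,4,6-tri(propan-2-yl)benzenesulfonohydrazide | CC(C)c1cc(C(C)C)c(S(=O)(=O)N/N=C2\C[C@H](C(C)C)CC[C@H]2C)c(C(C)C)c1 | intermediate
4 | cyclobutanone | O=C1CCC1 | starting material
5 | [(3S,6R)-6-methyl-3-(propan-2-yl)cyclohex-1-en-1-yl]lithium | [Li]C1=C[C@H](C(C)C)CC[C@H]1C | intermediate (not isolated)
6 | 1-[(3S,6R)-6-methyl-3-(propan-2-yl)cyclohex-1-en-1-yl]cyclobutan-1-ol | OC1(CCC1)C1=C[C@H](C(C)C)CC[C@H]1C | intermediate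
7 | (5R,10R)-10-methyl-7-(propan-2-yl)spiro[4.5]dec-6-en-1-one | O=C1CCC[C@@]12C=C(C(C)C)CC[C@H]2C | intermediate
8 | 2,4,6-trifluorobenzoyl chloride | O=C(Cl)c1c(F)cc(F)cc1F | starting material
9 | lithium (5R,10R)-10-methyl-7-(propan-2-yl)spiro[4.5]deca-1,6-dien-1-olate | [Li]OC1=CCC[C@@]12C=C(C(C)C)CC[C@H]2C | intermediate (not isolated)
10 | (5R,10R)-10-methyl-7-(propan-2-yl)-2-(2,4,6-trifluorobenzoyl)spiro[4.5]dec-6-en-1-one (C2 epimers and enol forms) | O=C1C(C(=O)c3c(F)cc(F)cc3F)CC[C@@]12C=C(C(C)C)CC[C@H]2C | intermediate (not isolated)
11 | (1R,6R)-6′,8′-difluoro-6-methyl-3-(propan-2-yl)-1′,2′-dihydro-9′H-spiro[cyclohex-2-ene-1,3′-cyclopenta[b]chromen]-9′-one | O=C1c2c(F)cc(F)cc2OC2=C1CC[C@@]21C=C(C(C)C)CC[C@H]1C | intermediate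
12 | (1R,6R)-6′,8′-bis[(4-methoxyphenyl)methoxy]-6-methyl-3-(propan-2-yl)-1′,2′-dihydro-9′H-spiro[cyclohex-2-ene-1,3′-cyclopenta[b]chromen]-9′-one | O=C1c2c(OCc3ccc(OC)cc3)cc(OCc3ccc(OC)cc3)cc2OC2=C1CC[C@@]21C=C(C(C)C)CC[C@H]1C | intermediate
13 | lithium (1R,3a′S,6R)-6′,8′-bis[(4-methoxyphenyl)methoxy]-6-methyl-3-(propan-2-yl)-1′,2′-dihydro-3a′H-spiro[cyclohex-2-ene-1,3′-cyclopenta[b]chromen]-9′-olate | [Li]OC1=C2CC[C@@]3(C=C(C(C)C)CC[C@H]3C)[C@@H]2Oc2cc(OCc3ccc(OC)cc3)cc(OCc3ccc(OC)cc3)c12 | intermediate (not isolated)
14 | (1R,3a′S,6R,9a′R)-6′,8′-bis[(4-methoxyphenyl)methoxy]-6,9a′-dimethyl-3-(propan-2-yl)-1′,2′,3a′,9a′-tetrahydro-9′H-spiro[cyclohex-2-ene-1,3′-cyclopenta[b]chromen]-9′-one | O=C1c2c(OCc3ccc(OC)cc3)cc(OCc3ccc(OC)cc3)cc2O[C@@H]2[C@@]1(C)CC[C@@]21C=C(C(C)C)CC[C@H]1C | intermediate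
15 | (1R,3a′S,6R,9a′R)-6′,8′-bis[(4-methoxyphenyl)methoxy]-6,9a′-dimethyl-9′-(2-methylpropyl)-3-(propan-2-yl)-1′,2′,9′,9a′-tetrahydro-3a′H-spiro[cyclohex-2-ene-1,3′-cyclopenta[b]chromen]-9′-ol (C9′ not specified) | CC(C)CC1(O)c2c(OCc3ccc(OC)cc3)cc(OCc3ccc(OC)cc3)cc2O[C@@H]2[C@@]1(C)CC[C@@]21C=C(C(C)C)CC[C@H]1C | intermediate
16 | (1R,3a′R,6R,9′R,9a′S)-6,9a′-dimethyl-9′-(2-methylpropyl)-3-(propan-2-yl)-1′,2′,9′,9a′-tetrahydro-3a′H-spiro[cyclohex-2-ene-1,3′-cyclopenta[b]chromene]-6′,8′-diol | CC(C)C[C@H]1c2c(O)cc(O)cc2O[C@@H]2[C@@]1(C)CC[C@@]21C=C(C(C)C)CC[C@H]1C | intermediate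
17 | 5′,7′-bis[(dimethyliminio)methyl] analogue of 18, dichloride | CC(C)C[C@H]1c2c(O)c(C=[N+](C)C)c(O)c(C=[N+](C)C)c2O[C@@H]2[C@@]1(C)CC[C@@]21C=C(C(C)C)CC[C@H]1C.[Cl-].[Cl-] | intermediate (not isolated)
18 | (1R,3a′R,6R,9′R,9a′S)-6′,8′-dihydroxy-6,9a′-dimethyl-9′-(2-methylpropyl)-3-(propan-2-yl)-1′,2′,9′,9a′-tetrahydro-3a′H-spiro[cyclohex-2-ene-1,3′-cyclopenta[b]chromene]-5′,7′-dicarbaldehyde | CC(C)C[C@H]1c2c(O)c(C=O)c(O)c(C=O)c2O[C@@H]2[C@@]1(C)CC[C@@]21C=C(C(C)C)CC[C@H]1C | target

## Step count and least certain steps

Total step count: 10. Longest linear sequence: 10 steps (1 → 18); 4 and 8 are commercial and enter directly.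

**Step 4 (key step).** Most likely failure: ring opening of the palladium cyclobutanolate by β-carbon elimination, or recovery of 6, because a trisubstituted alkene flanked by two branched allylic carbons coordinates divalent palladium slowly. Fallback, from 6 back to 7: the same 1,2-shift triggered by an episelenonium ion.
- PhSeCl (CH2Cl2, propylene oxide, −78 °C) should give the 6-(phenylselanyl) spiro ketone F1, with selenium on C6 anti to the migrated C2 and cis to H7.
- Oxidation (H2O2, pyridine, 0 °C → rt) and syn elimination of the selenoxide, which can only take H7, lead to 7.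
- The facial argument is unchanged (C2 anti to the C10 methyl group), and the episelenonium ions form reversibly, so only the productive one is consumed.

**Step 7.** Most likely failure: slow hydride transfer to the hindered C5 and, once enolate 13 exists, opening of ring B by β-elimination of the aryloxide in competition with C-methylation. Fallback, from 10 (isolated after an acidic quench of the first stage of step 5) back to 14: methylate before ring B is closed.
- C-Methylation of the 1,3-diketone (K2CO3, MeI, acetone) should give the 2-methyl diketone F2, the methyl group entering anti to C10.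
- LiAlH4 reduces both carbonyl groups, with hydride at C5 syn to C6–H, to the diol F3.
- NaH in DMF closes ring B by SNAr of the C5 alkoxide on an ortho fluoride to give the chromanol F4.
- Dess–Martin oxidation gives the difluorochromanone F5, and the double SNAr of step 6 then gives 14.

**Step 8.** Most likely failure: reduction of the ketone by β-hydride transfer from the isobutyl reagent, or no addition, because C7′ is flanked by the quaternary C4 and the peri ether on C6′. Fallback, from 14 back to 15: an allyl-type nucleophile, which adds to hindered ketones through a cyclic transition state.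
- CH2=C(CH3)CH2MgCl (THF, −78 °C) should give the methallyl carbinol F6.
- H2 with RhCl(PPh3)3 should saturate the 1,1-disubstituted double bond and leave the hindered trisubstituted C6=C7, giving 15.

**Step 9.** Most likely failure: hydride capture on the wrong face of the C7′ cation, whose two faces differ only in the C4 methyl group versus C3. Fallback, from 14 back to 16: reverse the order in which hydrogen and carbon reach C7′, which is stereocomplementary.
- NaBH4 reduces 14 to the secondary alcohol F7.
- BF3·OEt2 with trimethyl(2-methylallyl)silane (CH2Cl2, −78 °C, Hosomi–Sakurai reaction on the benzylic cation) should place the carbon nucleophile on the face that hydride preferred and leave H7′ on the other, giving the methallyl compound F8.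
- Hydrogenation with RhCl(PPh3)3 gives the isobutyl compound F9, and CF3CO2H/Et3SiH removes the two 4-methoxybenzyl groups to give 16.

**Step 10.** Most likely failure: incomplete second formylation, because the first formyl group deactivates the ring, or addition of HCl to C6=C7. Fallback, from 16 back to 18: magnesium-mediated ortho-formylation (MgCl2, Et3N, paraformaldehyde, MeCN, reflux). It is directed by the phenoxides, runs under basic conditions, can be repeated on the monoaldehyde, and makes no new isolated compound.

## Further compounds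

F1 | step 4 | 10-methyl-6-(phenylselanyl)-7-(propan-2-yl)spiro[4.5]decan-1-one, spiro carbon and C10 as in 7, selenium cis to H7 and anti to the migrated CH2 | O=C1CCC[C@@]12[C@@H]([Se]c3ccccc3)[C@H](C(C)C)CC[C@H]2C
F2 | step 7 | 2,10-dimethyl-7-(propan-2-yl)-2-(2,4,6-trifluorobenzoyl)spiro[4.5]dec-6-en-1-one, 2-methyl group on the face syn to C6 | O=C1[C@](C)(C(=O)c3c(F)cc(F)cc3F)CC[C@@]12C=C(C(C)C)CC[C@H]2C
F3 | step 7 | 2-[hydroxy(2,4,6-trifluorophenyl)methyl]-2,10-dimethyl-7-(propan-2-yl)spiro[4.5]dec-6-en-1-ol, ring hydroxyl cis to the aryl carbinol side chain | O[C@@H]1[C@](C)(C(O)c3c(F)cc(F)cc3F)CC[C@@]12C=C(C(C)C)CC[C@H]2C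
F4 | step 7 | 6′,8′-difluoro analogue of 14 reduced at C9′: cis-fused 6′,8′-difluoro-6,9a′-dimethyl-3-(propan-2-yl)chroman-9′-ol | OC1c2c(F)cc(F)cc2O[C@@H]2[C@@]1(C)CC[C@@]21C=C(C(C)C)CC[C@H]1C
F5 | step 7 | 6′,8′-difluoro analogue of 14 (difluorochromanone) | O=C1c2c(F)cc(F)cc2O[C@@H]2[C@@]1(C)CC[C@@]21C=C(C(C)C)CC[C@H]1C
F6 | step 8 | 9′-(2-methylprop-2-en-1-yl) analogue of 15 | CC(=C)CC1(O)c2c(OCc3ccc(OC)cc3)cc(OCc3ccc(OC)cc3)cc2O[C@@H]2[C@@]1(C)CC[C@@]21C=C(C(C)C)CC[C@H]1C
F7 | step 9 | 9′-hydroxy compound from reduction of 14 (secondary alcohol) | OC1c2c(OCc3ccc(OC)cc3)cc(OCc3ccc(OC)cc3)cc2O[C@@H]2[C@@]1(C)CC[C@@]21C=C(C(C)C)CC[C@H]1C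
F8 | step 9 | 9′-(2-methylprop-2-en-1-yl) analogue of F9, C9′ as in 16 | CC(=C)C[C@H]1c2c(OCc3ccc(OC)cc3)cc(OCc3ccc(OC)cc3)cc2O[C@@H]2[C@@]1(C)CC[C@@]21C=C(C(C)C)CC[C@H]1C
F9 | step 9 | 6′,8′-bis(4-methoxybenzyl) ether of 16 | CC(C)C[C@H]1c2c(OCc3ccc(OC)cc3)cc(OCc3ccc(OC)cc3)cc2O[C@@H]2[C@@]1(C)CC[C@@]21C=C(C(C)C)CC[C@H]1C
F0 | step 10 | none | none
A1 | alternative 1 | (10R)-2,10-dimethyl-7-(propan-2-yl)spiro[4.5]deca-1,6-diene (spiroaxa-4,6-diene), spiro carbon as in 7 | CC1=C[C@@]2(CC1)C=C(C(C)C)CC[C@H]2C
A2 | alternative 1 | ortho-quinone methide of 2,4-diformylphloroglucinol and 3-methylbutanal | CC(C)CC=C1C(=O)C(C=O)=C(O)C(C=O)=C1O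
A3 | alternative 1 | constitutional isomer of 18 with the ring oxygen on C4 and C7′ on C5 (new centres not specified) | CC(C)CC1c2c(O)c(C=O)c(O)c(C=O)c2OC2(C)CC[C@@]3(C=C(C(C)C)CC[C@H]3C)C12
A4 | alternative 2 | tert-butyldimethylsilyl enol ether of (5R,10R)-2,10-dimethyl-7-(propan-2-yl)spiro[4.5]dec-6-en-1-one | CC1=C(O[Si](C)(C)C(C)(C)C)[C@@]2(CC1)C=C(C(C)C)CC[C@H]2C
A5 | alternative 2 | C5 silyloxy ketal cycloadduct of A4 and A2 (C4, C5 and C7′ not specified) | CC(C)CC1c2c(O)c(C=O)c(O)c(C=O)c2OC2(O[Si](C)(C)C(C)(C)C)C1(C)CC[C@@]21C=C(C(C)C)CC[C@H]1C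
A6 | alternative 3 | 4H-chromene from 7, 2,4-diformylphloroglucinol and 3-methylbutanal (C7′ not specified) | CC(C)CC1c2c(O)c(C=O)c(O)c(C=O)c2OC2=C1CC[C@@]21C=C(C(C)C)CC[C@H]1C
A7 | alternative 3 | C4–C5 cyclopropane of A6 (new centres not specified) | CC(C)CC1c2c(O)c(C=O)c(O)c(C=O)c2OC23CC13CC[C@@]21C=C(C(C)C)CC[C@H]1C
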